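**Retrosynthetic overview**
- Target ⇐ global hydrogenolysis of a benzyl/diphenylmethylene-protected digallate ⇐ site-selective double esterification of a protected dimer triol.
- Both pyran (C) rings are cut at C4–C4a at once: a bis-epoxide diaryl ether closes twice by intramolecular Friedel–Crafts epoxy–arene alkylation. The upper ring closes first (benzylic oxirane, sets C4), the lower ring second (terminal oxirane).
- The central (lower A) ring is a para-substituted, symmetric 3,5-bis(benzyloxy)phenol aldehyde, so only the 4→6 linkage can form.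
- Upper arm: Claisen–Schmidt chalcone → Juliá–Colonna epoxide → Zn(BH4)2 (erythro) → Mitsunobu aryl ether (inversion). Lower arm: Sharpless kinetic-resolution epoxy alcohol → Mitsunobu (inversion).
- Ring order: benzodioxole (protecting ring) → two oxiranes → both pyran rings in one operation.

Assumption: 3,5-bis(benzyloxy)phenol, 1-[3,4-bis(benzyloxy)phenyl]ethanone and 3,4,5-tris(benzyloxy)benzoic acid are bought as catalogue compounds.

**Route**

Step 1
Reactants: 1 3,4,5-trihydroxybenzaldehyde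
Product: 2 7-hydroxy-2,2-diphenyl-1,3-benzodioxole-5-carbaldehyde
Conditions: Ph2CCl2, Ph2O, 175 °C
Reagents that add atoms: dichlorodiphenylmethane, ClC(Cl)(c1ccccc1)c1ccccc1
Why: Ketalisation of one catechol pair of the pyrogallol (benzodioxole formation; either adjacent pair gives the same product by symmetry) leaves exactly one phenol free, and no stereocentre is formed.

Step 2
Reactants: 2 7-hydroxy-2,2-diphenyl-1,3-benzodioxole-5-carbaldehyde
Product: 3 7-(allyloxy)-2,2-diphenyl-1,3-benzodioxole-5-carbaldehyde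
Conditions: allyl bromide, K2CO3, DMF, rt
Reagents that add atoms: allyl bromide, C=CCBr
Why: Williamson etherification; the allyl ether tolerates Grignard, base, Mitsunobu and Lewis acid and is later removed by Pd(0) without touching benzyl ethers.

Step 3
Reactants: 3 7-(allyloxy)-2,2-diphenyl-1,3-benzodioxole-5-carbaldehyde
Product: 4 rac-1-[7-(allyloxy)-2,2-diphenyl-1,3-benzodioxol-5-yl]prop-2-en-1-ol
Conditions: CH2=CHMgBr, THF, −78 → 0 °C; then H2O
Reagents that add atoms: vinylmagnesium bromide, C=C[Mg]Br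
Why: Grignard 1,2-addition to the aldehyde gives the racemic aryl vinyl carbinol needed for resolution.

Step 4
Reactants: 4 rac-1-[7-(allyloxy)-2,2-diphenyl-1,3-benzodioxol-5-yl]prop-2-en-1-ol
Product: 5 (S)-[7-(allyloxy)-2,2-diphenyl-1,3-benzodioxol-5-yl][(2R)-oxiran-2-yl]methanol (erythro)
Conditions: Ti(OiPr)4 (10 mol%), L-(+)-DIPT (15 mol%), t-BuOOH (0.6 equiv), 4 Å MS, CH2Cl2, −20 °C
Reagents that add atoms: tert-butyl hydroperoxide, CC(C)(C)OO
Why: Sharpless kinetic resolution (Katsuki–Sharpless epoxidation): the L-(+)-tartrate catalyst epoxidises only the (R)-carbinol on one alkene face, giving the erythro (1S,2R) epoxy alcohol, which fixes lower C3 and, before inversion, lower C2.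

Step 5
Reactants: 6 3,5-bis(benzyloxy)phenol
Product: 7 2,6-bis(benzyloxy)-4-hydroxybenzaldehyde
Conditions: POCl3, DMF, MeCN, 0 °C → rt; then H2O
Reagents that add atoms: N,N-dimethylformamide, CN(C)C=O; water, O
Why: Vilsmeier–Haack formylation occurs mainly para to the free OH (between the two benzyloxy groups); the minor chelated ortho isomer is removed by chromatography.

Step 6
Reactants: 5 (S)-[7-(allyloxy)-2,2-diphenyl-1,3-benzodioxol-5-yl][(2R)-oxiran-2-yl]methanol; 7 2,6-bis(benzyloxy)-4-hydroxybenzaldehyde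
Product: 8 2,6-bis(benzyloxy)-4-{(R)-[7-(allyloxy)-2,2-diphenyl-1,3-benzodioxol-5-yl][(2R)-oxiran-2-yl]methoxy}benzaldehyde
Conditions: PPh3, DIAD, THF, 0 °C → rt
Reagents that add atoms: none
Why: Mitsunobu etherification with the acidic para-formyl phenol proceeds by SN2 inversion at the benzylic carbinol (S → R; the adjacent oxirane disfavours ionisation), which sets lower C2.

Step 7
Reactants: 8 aldehyde from step 6; 9 1-[3,4-bis(benzyloxy)phenyl]ethan-1-one
Product: 10 (E)-1-[3,4-bis(benzyloxy)phenyl]-3-[2,6-bis(benzyloxy)-4-{(R)-[7-(allyloxy)-2,2-diphenyl-1,3-benzodioxol-5-yl][(2R)-oxiran-2-yl]methoxy}phenyl]prop-2-en-1-one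
Conditions: Ba(OH)2·8H2O, MeOH/THF, 40 °C
Reagents that add atoms: none
Why: Claisen–Schmidt aldol condensation of a non-enolisable aldehyde with the methyl ketone gives the thermodynamic E-enone; the mild heterogeneous base spares the terminal oxirane.

Step 8
Reactants: 10 (E)-chalcone from step 7
Product: 11 [3,4-bis(benzyloxy)phenyl]{(2R,3S)-3-[2,6-bis(benzyloxy)-4-{(R)-[7-(allyloxy)-2,2-diphenyl-1,3-benzodioxol-5-yl][(2R)-oxiran-2-yl]methoxy}phenyl]oxiran-2-yl}methanone
Conditions: poly-L-leucine, urea·H2O2, DBU, THF, rt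
Reagents that add atoms: hydrogen peroxide (as its urea adduct), OO
Why: Juliá–Colonna epoxidation (asymmetric Weitz–Scheffer): the helical poly-L-leucine delivers hydroperoxide to one enone face, giving the trans (2R,3S) epoxy ketone, which sets upper C3 and, before inversion, upper C4.

Step 9
Reactants: 11 epoxy ketone from step 8
Product: 12 (S)-[3,4-bis(benzyloxy)phenyl]{(2S,3S)-3-[2,6-bis(benzyloxy)-4-{(R)-[7-(allyloxy)-2,2-diphenyl-1,3-benzodioxol-5-yl][(2R)-oxiran-2-yl]methoxy}phenyl]oxiran-2-yl}methanol (erythro; oxirane geometry unchanged, the C-2 descriptor changes only through CIP priorities)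
Conditions: Zn(BH4)2, Et2O, −20 °C
Reagents that add atoms: none
Why: Chelation-controlled reduction (Zn bridges the carbonyl and oxirane oxygens, hydride enters from the side of the α-hydrogen) gives the erythro (S)-carbinol.

Step 10
Reactants: 12 epoxy alcohol from step 9; 6 3,5-bis(benzyloxy)phenol
Product: 13 1,3-bis(benzyloxy)-5-[(R)-[3,4-bis(benzyloxy)phenyl]{(2R,3S)-3-[2,6-bis(benzyloxy)-4-{(R)-[7-(allyloxy)-2,2-diphenyl-1,3-benzodioxol-5-yl][(2R)-oxiran-2-yl]methoxy}phenyl]oxiran-2-yl}methoxy]benzene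
Conditions: PPh3, DIAD, toluene, 0 °C → rt
Reagents that add atoms: none
Why: A second Mitsunobu etherification inverts the benzylic carbinol (S → R) and so sets upper C2 in the threo relationship to C3 that leads to the 2,3-cis ring.

Step 11
Reactants: 13 bis-epoxide diaryl ether from step 10
Product: 15 benzyl-protected epicatechin-(4β→6)-epigallocatechin diol (both pyran rings closed), via upper-ring-closed flavan-3-ol epoxide 14 (not isolated)
Conditions: BF3·OEt2 (0.3 equiv), CH2Cl2 (5 mM), −78 → 0 °C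
Reagents that add atoms: none
Why: Proposed new method: a twofold intramolecular Friedel–Crafts epoxy–arene cyclization run as one cascade — BF3 activates the benzylic oxirane carbon (stabilised by the 2,6-bis(benzyloxy)-4-alkoxyphenyl ring) and the ortho carbon of the tethered 3,5-bis(benzyloxy)phenyl ether attacks it anti to the departing oxygen through a chair transition state with the B-ring equatorial (6-endo, inversion at C4, giving the 2,3-cis-3,4-trans upper ring of 14), after which the central ring, electron-rich again, opens the terminal oxirane at CH2 (6-endo) to close the lower ring without touching lower C2/C3; because the central ring is symmetric only the 4→6 connectivity can form; the closest known reaction type is the Lewis-acid- or HFIP-promoted 6-endo cyclization of aryl glycidyl ethers to chroman-3-ols and trans-4-arylchroman-3-ols.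

Step 12
Reactants: 15 protected dimer diol from step 11
Product: 16 protected dimer triol (lower B-ring 3-OH free)
Conditions: Pd(PPh3)4 (5 mol%), morpholine, THF, rt
Reagents that add atoms: none
Why: Tsuji–Trost deallylation via a π-allyl palladium complex trapped by morpholine frees only the lower B-ring phenol; benzyl ethers, ketal and stereocentres are untouched.

Step 13
Reactants: 16 protected dimer triol; 17 3,4,5-tris(benzyloxy)benzoic acid (2.1 equiv)
Product: 18 protected lower-unit 3-O- and B-ring 3-O-bis[3,4,5-tris(benzyloxy)benzoyl] dimer (upper 3-OH free)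
Conditions: DCC, DMAP, CH2Cl2, 0 °C → rt
Reagents that add atoms: none
Why: Steglich esterification acylates the phenol and the lower C3–OH (flanked by CH2), while the axial upper C3–OH, buttressed by the C4 aryl group with two ortho benzyloxy groups, is expected to react much more slowly; no stereocentre is involved.

Step 14
Reactants: 18 protected digallate
Product: 19 (−)-epicatechin-(4β→6)-(−)-epigallocatechin 3,3'-di-O-gallate (CNP0237700.1)
Conditions: H2 (1 atm), Pd(OH)2/C, THF/MeOH, rt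
Reagents that add atoms: none
Why: Catalytic hydrogenolysis cleaves the twelve benzyl ethers and the diphenylmethylene ketal, while the esters, the interflavan bond and the C2–O1 bonds survive, as is standard for benzylated procyanidin gallates.

**Compound list**

1 | 3,4,5-trihydroxybenzaldehyde | O=Cc1cc(O)c(O)c(O)c1 | starting material
2 | 7-hydroxy-2,2-diphenyl-1,3-benzodioxole-5-carbaldehyde | O=Cc1cc(O)c2OC(c3ccccc3)(c3ccccc3)Oc2c1 | intermediate
3 | 7-(allyloxy)-2,2-diphenyl-1,3-benzodioxole-5-carbaldehyde | O=Cc1cc(OCC=C)c2OC(c3ccccc3)(c3ccccc3)Oc2c1 | intermediate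
4 | rac-1-[7-(allyloxy)-2,2-diphenyl-1,3-benzodioxol-5-yl]prop-2-en-1-ol (racemic) | OC(C=C)c1cc(OCC=C)c2OC(c3ccccc3)(c3ccccc3)Oc2c1 | intermediate
5 | (S)-[7-(allyloxy)-2,2-diphenyl-1,3-benzodioxol-5-yl][(2R)-oxiran-2-yl]methanol (erythro) | O[C@@H](c1cc(OCC=C)c2OC(c3ccccc3)(c3ccccc3)Oc2c1)[C@H]1CO1 | intermediate
6 | 3,5-bis(benzyloxy)phenol | Oc1cc(OCc2ccccc2)cc(OCc2ccccc2)c1 | starting material
7 | 2,6-bis(benzyloxy)-4-hydroxybenzaldehyde | O=Cc1c(OCc2ccccc2)cc(O)cc1OCc1ccccc1 | intermediate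
8 | 2,6-bis(benzyloxy)-4-{(R)-[7-(allyloxy)-2,2-diphenyl-1,3-benzodioxol-5-yl][(2R)-oxiran-2-yl]methoxy}benzaldehyde | O=Cc1c(OCc2ccccc2)cc(O[C@H](c2cc(OCC=C)c3OC(c4ccccc4)(c4ccccc4)Oc3c2)[C@H]2CO2)cc1OCc1ccccc1 | intermediate
9 | 1-[3,4-bis(benzyloxy)phenyl]ethan-1-one | CC(=O)c1ccc(OCc2ccccc2)c(OCc2ccccc2)c1 | starting material
10 | (E)-chalcone: 1-[3,4-bis(benzyloxy)phenyl]-3-[aryl of 8]prop-2-en-1-one, lower stereocentres as in 8 | O=C(/C=C/c1c(OCc2ccccc2)cc(O[C@H](c2cc(OCC=C)c3OC(c4ccccc4)(c4ccccc4)Oc3c2)[C@H]2CO2)cc1OCc1ccccc1)c1ccc(OCc2ccccc2)c(OCc2ccccc2)c1 | intermediate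
11 | trans-(2R,3S)-epoxy ketone of 10 | O=C(c1ccc(OCc2ccccc2)c(OCc2ccccc2)c1)[C@@H]1O[C@H]1c1c(OCc2ccccc2)cc(O[C@H](c2cc(OCC=C)c3OC(c4ccccc4)(c4ccccc4)Oc3c2)[C@H]2CO2)cc1OCc1ccccc1 | intermediate
12 | erythro epoxy alcohol: (S)-carbinol, (2S,3S)-oxirane (same oxirane geometry as 11) | O[C@@H](c1ccc(OCc2ccccc2)c(OCc2ccccc2)c1)[C@@H]1O[C@H]1c1c(OCc2ccccc2)cc(O[C@H](c2cc(OCC=C)c3OC(c4ccccc4)(c4ccccc4)Oc3c2)[C@H]2CO2)cc1OCc1ccccc1 | intermediate
13 | bis-epoxide diaryl ether: 3,5-bis(benzyloxy)phenyl ether of 12 with inverted (R) ether carbon, (2R,3S)-oxirane | C(c1ccccc1)Oc1cc(OCc2ccccc2)cc(O[C@H](c2ccc(OCc3ccccc3)c(OCc3ccccc3)c2)[C@@H]2O[C@H]2c2c(OCc3ccccc3)cc(O[C@H](c3cc(OCC=C)c4OC(c5ccccc5)(c5ccccc5)Oc4c3)[C@H]3CO3)cc2OCc2ccccc2)c1 | intermediate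
14 | upper-ring-closed flavan-3-ol epoxide: (2R,3R,4S)-5,7,3',4'-tetra-O-benzyl-epicatechin carrying at C4β the 2,6-bis(benzyloxy)-4-{(R)-aryl[(2R)-oxiranyl]methoxy}phenyl group | C=CCOc1cc([C@@H](Oc2cc(OCc6ccccc6)c([C@H]3c4c(OCc6ccccc6)cc(OCc6ccccc6)cc4O[C@H](c4ccc(OCc6ccccc6)c(OCc6ccccc6)c4)[C@@H]3O)c(OCc6ccccc6)c2)[C@H]2CO2)cc2OC(c3ccccc3)(c3ccccc3)Oc12 | intermediate (not isolated)
15 | 5,7,3',4'-tetra-O-benzyl-epicatechin-(4β→6)-[3'-O-allyl-5,7-di-O-benzyl-4',5'-O-diphenylmethylene-epigallocatechin]; upper 2R,3R,4R, lower 2R,3R; both 3-OH free | C=CCOc1cc([C@H]2Oc3cc(OCc6ccccc6)c([C@H]4c5c(OCc6ccccc6)cc(OCc6ccccc6)cc5O[C@H](c5ccc(OCc6ccccc6)c(OCc6ccccc6)c5)[C@@H]4O)c(OCc6ccccc6)c3C[C@H]2O)cc2OC(c3ccccc3)(c3ccccc3)Oc12 | intermediate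
16 | de-allylated triol of 15 (lower B-ring 3-OH and both C3–OH free) | Oc1cc([C@H]2Oc3cc(OCc6ccccc6)c([C@H]4c5c(OCc6ccccc6)cc(OCc6ccccc6)cc5O[C@H](c5ccc(OCc6ccccc6)c(OCc6ccccc6)c5)[C@@H]4O)c(OCc6ccccc6)c3C[C@H]2O)cc2OC(c3ccccc3)(c3ccccc3)Oc12 | intermediate
17 | 3,4,5-tris(benzyloxy)benzoic acid | OC(=O)c1cc(OCc2ccccc2)c(OCc2ccccc2)c(OCc2ccccc2)c1 | starting material
18 | protected digallate: 16 esterified at lower C3–O and lower B-ring 3-O with 3,4,5-tris(benzyloxy)benzoyl; upper 3-OH free | O=C(Oc1cc([C@H]2Oc3cc(OCc6ccccc6)c([C@H]4c5c(OCc6ccccc6)cc(OCc6ccccc6)cc5O[C@H](c5ccc(OCc6ccccc6)c(OCc6ccccc6)c5)[C@@H]4O)c(OCc6ccccc6)c3C[C@H]2OC(=O)c2cc(OCc6ccccc6)c(OCc6ccccc6)c(OCc6ccccc6)c2)cc2OC(c3ccccc3)(c3ccccc3)Oc12)c1cc(OCc6ccccc6)c(OCc6ccccc6)c(OCc6ccccc6)c1 | intermediate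
19 | (−)-epicatechin-(4β→6)-(−)-epigallocatechin 3,3'-di-O-gallate; upper 2R,3R,4S, lower 2R,3R | O=C(Oc1cc([C@H]2Oc3cc(O)c([C@H]4c5c(O)cc(O)cc5O[C@H](c5ccc(O)c(O)c5)[C@@H]4O)c(O)c3C[C@H]2OC(=O)c2cc(O)c(O)c(O)c2)cc(O)c1O)c1cc(O)c(O)c(O)c1 | target

**Step count**
Total steps: 14. Longest linear sequence: 13 (1 → 2 → 3 → 4 → 5 → 8 → 10 → 11 → 12 → 13 → 15 → 16 → 18 → 19; step 5 is a side branch).

**Three steps most likely to fail, each with a fallback**

Step 11 (double cyclization). The benzylic oxirane may rearrange (hydride shift to a ketone) or give C4 epimers instead of being trapped cleanly by the tethered arene. The fallback forms the two bonds of the upper ring in the opposite order and sets out from 12. Intermolecular Friedel–Crafts opening of the benzylic oxirane of 12 by phenol 6 in HFIP at 0 °C (C-alkylation ortho to the free OH, inversion at C4; the para-alkylated isomer cannot cyclize and is separated) gives 1-[3,4-bis(benzyloxy)phenyl]-3-[2,4-bis(benzyloxy)-6-hydroxyphenyl]-3-[central aryl of 12]propane-1,2-diol F1 (C1 and C2 as in 12, C3 inverted). Mitsunobu cycloetherification of F1 (PPh3, DIAD, THF; the phenol displaces the benzylic C1–OH with inversion) closes the upper pyran and comes back to the route at 14. Compound 14 is then isolated and its terminal oxirane closed to 15 as a separate Friedel–Crafts step.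

Step 8 (Juliá–Colonna epoxidation). The enone is deactivated and hindered by the 2,6-bis(benzyloxy)-4-alkoxyphenyl group, so rate and ee may be poor. The fallback replaces nucleophilic epoxidation of the enone by hydroxyl-directed electrophilic epoxidation of an electron-rich alkene and sets out from 10. Luche reduction (NaBH4, CeCl3·7H2O, MeOH/THF, −20 °C) gives the allylic alcohol (E)-1-[3,4-bis(benzyloxy)phenyl]-3-[central aryl of 10]prop-2-en-1-ol F2 as a mixture of carbinol epimers. Sharpless epoxidation under kinetic-resolution conditions (Ti(OiPr)4, L-(+)-DIPT, t-BuOOH, 4 Å MS, −20 °C) converts only the (1R)-epimer into the erythro trans-epoxy alcohol and comes back to the route at 12. The unreacted (1S)-epimer can be re-oxidised with MnO2 to 10.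

Step 13 (site-selective double galloylation). The upper C3–OH may compete with the lower one. The fallback replaces kinetic differentiation by temporal differentiation and sets out from 14, isolated by quenching step 11 at −78 °C, when the upper C3–OH is the only hydroxyl. Benzylation (NaH, BnBr, Bu4NI, DMF, 0 °C → rt) gives the upper 3-O-benzyl ether of 14 F3. BF3·OEt2 in CH2Cl2 then closes the lower ring to the upper 3-O-benzyl ether of 15 F4. Pd(PPh3)4/morpholine removes the allyl group to give the upper 3-O-benzyl diol F5. Exhaustive esterification with excess 17 (DCC, DMAP) gives the upper 3-O-benzyl digallate F6. Hydrogenolysis (H2, Pd(OH)2/C) removes thirteen benzyl groups and the ketal and comes back to the route at 19.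

**Further compounds**

F1 | step 11 | 1-[3,4-bis(benzyloxy)phenyl]-3-[2,4-bis(benzyloxy)-6-hydroxyphenyl]-3-[2,6-bis(benzyloxy)-4-{(R)-[7-(allyloxy)-2,2-diphenyl-1,3-benzodioxol-5-yl][(2R)-oxiran-2-yl]methoxy}phenyl]propane-1,2-diol | O[C@@H](c1ccc(OCc2ccccc2)c(OCc2ccccc2)c1)[C@H](O)[C@@H](c1c(OCc2ccccc2)cc(O[C@H](c2cc(OCC=C)c3OC(c4ccccc4)(c4ccccc4)Oc3c2)[C@H]2CO2)cc1OCc1ccccc1)c1c(O)cc(OCc2ccccc2)cc1OCc1ccccc1
F2 | step 8 | (E)-1-[3,4-bis(benzyloxy)phenyl]-3-[2,6-bis(benzyloxy)-4-{(R)-[7-(allyloxy)-2,2-diphenyl-1,3-benzodioxol-5-yl][(2R)-oxiran-2-yl]methoxy}phenyl]prop-2-en-1-ol (both carbinol epimers) | OC(/C=C/c1c(OCc2ccccc2)cc(O[C@H](c2cc(OCC=C)c3OC(c4ccccc4)(c4ccccc4)Oc3c2)[C@H]2CO2)cc1OCc1ccccc1)c1ccc(OCc2ccccc2)c(OCc2ccccc2)c1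
F3 | step 13 | upper 3-O-benzyl ether of 14 | C=CCOc1cc([C@@H](Oc2cc(OCc6ccccc6)c([C@H]3c4c(OCc6ccccc6)cc(OCc6ccccc6)cc4O[C@H](c4ccc(OCc6ccccc6)c(OCc6ccccc6)c4)[C@@H]3OCc6ccccc6)c(OCc6ccccc6)c2)[C@H]2CO2)cc2OC(c3ccccc3)(c3ccccc3)Oc12
F4 | step 13 | upper 3-O-benzyl ether of 15 (lower 3-OH free) | C=CCOc1cc([C@H]2Oc3cc(OCc6ccccc6)c([C@H]4c5c(OCc6ccccc6)cc(OCc6ccccc6)cc5O[C@H](c5ccc(OCc6ccccc6)c(OCc6ccccc6)c5)[C@@H]4OCc6ccccc6)c(OCc6ccccc6)c3C[C@H]2O)cc2OC(c3ccccc3)(c3ccccc3)Oc12
F5 | step 13 | upper 3-O-benzyl ether of 16 (lower 3-OH and lower B-ring 3-OH free) | Oc1cc([C@H]2Oc3cc(OCc6ccccc6)c([C@H]4c5c(OCc6ccccc6)cc(OCc6ccccc6)cc5O[C@H](c5ccc(OCc6ccccc6)c(OCc6ccccc6)c5)[C@@H]4OCc6ccccc6)c(OCc6ccccc6)c3C[C@H]2O)cc2OC(c3ccccc3)(c3ccccc3)Oc12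
F6 | step 13 | upper 3-O-benzyl ether of 18 | O=C(Oc1cc([C@H]2Oc3cc(OCc6ccccc6)c([C@H]4c5c(OCc6ccccc6)cc(OCc6ccccc6)cc5O[C@H](c5ccc(OCc6ccccc6)c(OCc6ccccc6)c5)[C@@H]4OCc6ccccc6)c(OCc6ccccc6)c3C[C@H]2OC(=O)c2cc(OCc6ccccc6)c(OCc6ccccc6)c(OCc6ccccc6)c2)cc2OC(c3ccccc3)(c3ccccc3)Oc12)c1cc(OCc6ccccc6)c(OCc6ccccc6)c(OCc6ccccc6)c1
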